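## Retrosynthetic overview

1. The C8 ketone comes last, by allylic-selective oxidation of an 8-hydroxy carotenoid triol. C11=C12 is cut by a Wittig union of a C25 acetylenic tributylphosphonium salt with a C15 epoxy enal.
2. The C25 salt comes from a C10 trienedial and a C15 enynyl phosphonium salt (C11'=C12' Wittig). That C15 unit comes from a Sonogashira coupling (C6'–C7') of a ring enol triflate with (E)-3-methylpent-2-en-4-yn-1-ol.
3. The C15 epoxy enal comes from a chromium/nickel coupling (C8–C9) of a β,γ-epoxy aldehyde with ethyl (E)-3-iodobut-2-enoate. The aldehyde arises by methylenation/hydroboration/oxidation (adds C8) of a Sharpless epoxy aldehyde, itself from carbonylation (adds C7) of the same enol triflate.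
4. Rings: neither carbocycle is built. Both come from ketoisophorone through one (4R)-silyloxy enol triflate (ene-reductase, then ketoreductase, give (4R,6R)-actinol). The only ring formed is the oxirane of ring A (Sharpless epoxidation); ring B is carried unchanged.

Assumption: the C8 carbinol made in the chromium-mediated coupling is a temporary stereocentre erased by the last step, so it is formed without control and the intermediates carrying it are C8-epimer pairs (drawn with C8 unspecified); every other stereocentre is single and defined.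

## Route

Step 1
Reactants: 1 2,6,6-trimethylcyclohex-2-ene-1,4-dione (ketoisophorone)
Product: 2 (6R)-2,2,6-trimethylcyclohexane-1,4-dione
Conditions: ene-reductase (flavin-dependent, Old Yellow Enzyme family), NAD(P)+ cat., formate dehydrogenase, HCO2Na, phosphate buffer pH 7.0, 30 °C
Reagents that add atoms: none
Why: Biocatalytic asymmetric conjugate reduction, in which the reduced flavin delivers hydride and an active-site tyrosine the proton in a trans fashion to one face of the activated C=C, setting the first stereocentre (6R) on an achiral substrate.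

Step 2
Reactants: 2 (6R)-2,2,6-trimethylcyclohexane-1,4-dione
Product: 3 (4R,6R)-4-hydroxy-2,2,6-trimethylcyclohexan-1-one
Conditions: ketoreductase (NADH-dependent alcohol dehydrogenase of the short-chain dehydrogenase/reductase class, levodione-reductase type), NAD+ cat., formate dehydrogenase, HCO2Na, phosphate buffer pH 7.0, 30 °C
Reagents that add atoms: none
Why: Enzymatic carbonyl reduction, regioselective for the unhindered C4 ketone (C1 is flanked by two substituted carbons), with enzyme-controlled hydride delivery giving the 4R alcohol trans to the C6 methyl.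

Step 3
Reactants: 3 (4R,6R)-4-hydroxy-2,2,6-trimethylcyclohexan-1-one
Product: 4 (4R,6R)-4-(tert-butyldimethylsilyloxy)-2,2,6-trimethylcyclohexan-1-one
Conditions: TBSCl, imidazole, DMF, rt
Reagents that add atoms: tert-butyldimethylsilyl chloride CC(C)(C)[Si](C)(C)Cl
Why: Standard imidazole-promoted silylation of an unhindered secondary alcohol, no stereocentre touched.

Step 4
Reactants: 4 (4R,6R)-4-(tert-butyldimethylsilyloxy)-2,2,6-trimethylcyclohexan-1-one
Product: 6 (4R)-4-(tert-butyldimethylsilyloxy)-2,6,6-trimethylcyclohex-1-en-1-yl trifluoromethanesulfonate, via lithium enolate 5 (not isolated)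
Conditions: LiN(iPr)2, THF, −78 → 0 °C; then PhNTf2, 0 °C → rt
Reagents that add atoms: N-phenylbis(trifluoromethanesulfonimide) O=S(=O)(N(c1ccccc1)S(=O)(=O)C(F)(F)F)C(F)(F)F
Why: Enolate O-triflation, regiochemically unambiguous because only C6 carries an α-hydrogen (C2 is quaternary); the C6 stereocentre becomes sp2 and C4 is unaffected.

Step 5
Reactants: 6 (4R)-4-(tert-butyldimethylsilyloxy)-2,6,6-trimethylcyclohex-1-en-1-yl trifluoromethanesulfonate; 7 (E)-3-methylpent-2-en-4-yn-1-ol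
Product: 8 (2E)-5-[(4R)-4-(tert-butyldimethylsilyloxy)-2,6,6-trimethylcyclohex-1-en-1-yl]-3-methylpent-2-en-4-yn-1-ol
Conditions: Pd(PPh3)4 (5 mol %), CuI (10 mol %), iPr2NH, DMF, rt → 40 °C
Reagents that add atoms: none
Why: Sonogashira coupling, in which zerovalent palladium inserts into the vinyl C–OTf bond and the copper acetylide of 7 transmetalates, forming C6'–C7' with the ring double bond fixed and the (E)-enynol geometry untouched.

Step 6
Reactants: 8 (2E)-5-[(4R)-4-(tert-butyldimethylsilyloxy)-2,6,6-trimethylcyclohex-1-en-1-yl]-3-methylpent-2-en-4-yn-1-ol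
Product: 9 (4R)-1-[(3E)-5-bromo-3-methylpent-3-en-1-yn-1-yl]-4-(tert-butyldimethylsilyloxy)-2,6,6-trimethylcyclohex-1-ene
Conditions: CBr4, PPh3, CH2Cl2, −20 → 0 °C
Reagents that add atoms: carbon tetrabromide BrC(Br)(Br)Br
Why: Appel bromination of a primary allylic alcohol under neutral conditions, which keeps the silyl ether and the (E)-alkene.

Step 7
Reactants: 9 (4R)-1-[(3E)-5-bromo-3-methylpent-3-en-1-yn-1-yl]-4-(tert-butyldimethylsilyloxy)-2,6,6-trimethylcyclohex-1-ene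
Product: 10 tributyl{(2E)-5-[(4R)-4-(tert-butyldimethylsilyloxy)-2,6,6-trimethylcyclohex-1-en-1-yl]-3-methylpent-2-en-4-yn-1-yl}phosphonium bromide
Conditions: PBu3, EtOAc, rt
Reagents that add atoms: tributylphosphine CCCCP(CCCC)CCCC
Why: SN2 quaternisation of a primary allylic bromide by a strongly nucleophilic trialkylphosphine.

Step 8
Reactants: 10 tributyl{(2E)-5-[(4R)-4-(tert-butyldimethylsilyloxy)-2,6,6-trimethylcyclohex-1-en-1-yl]-3-methylpent-2-en-4-yn-1-yl}phosphonium bromide; 11 (2E,4E,6E)-2,7-dimethylocta-2,4,6-trienedial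
Product: 13 (2E,4E,6E,8E,10E)-13-[(4R)-4-(tert-butyldimethylsilyloxy)-2,6,6-trimethylcyclohex-1-en-1-yl]-2,7,11-trimethyltrideca-2,4,6,8,10-pentaen-12-ynal, via tributylphosphonium ylide 12 (not isolated)
Conditions: NaOMe, MeOH/CH2Cl2, 0 °C → rt; 11 in excess (3 equiv); dark
Reagents that add atoms: none
Why: Wittig olefination with a semistabilised trialkylphosphonium ylide, which favours the (E)-alkene at the new C11'=C12' bond, while the excess of the symmetrical dialdehyde enforces mono-olefination.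

Step 9
Reactants: 13 (2E,4E,6E,8E,10E)-13-[(4R)-4-(tert-butyldimethylsilyloxy)-2,6,6-trimethylcyclohex-1-en-1-yl]-2,7,11-trimethyltrideca-2,4,6,8,10-pentaen-12-ynal
Product: 14 (2E,4E,6E,8E,10E)-13-[(4R)-4-(tert-butyldimethylsilyloxy)-2,6,6-trimethylcyclohex-1-en-1-yl]-2,7,11-trimethyltrideca-2,4,6,8,10-pentaen-12-yn-1-ol
Conditions: NaBH4, MeOH/THF, 0 °C
Reagents that add atoms: none
Why: Borohydride 1,2-reduction of a polyenal to the allylic alcohol without touching the polyene or the alkyne.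

Step 10
Reactants: 14 (2E,4E,6E,8E,10E)-13-[(4R)-4-(tert-butyldimethylsilyloxy)-2,6,6-trimethylcyclohex-1-en-1-yl]-2,7,11-trimethyltrideca-2,4,6,8,10-pentaen-12-yn-1-ol
Product: 15 (4R)-1-[(3E,5E,7E,9E,11E)-13-bromo-3,7,12-trimethyltrideca-3,5,7,9,11-pentaen-1-yn-1-yl]-4-(tert-butyldimethylsilyloxy)-2,6,6-trimethylcyclohex-1-ene
Conditions: CBr4, PPh3 (1.05 equiv), CH2Cl2, −30 °C; cold filtration, used at once
Reagents that add atoms: carbon tetrabromide BrC(Br)(Br)Br
Why: Appel bromination at low temperature gives the labile polyenyl bromide without acid, which would ionise the polyenyl alcohol.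

Step 11
Reactants: 15 (4R)-1-[(3E,5E,7E,9E,11E)-13-bromo-3,7,12-trimethyltrideca-3,5,7,9,11-pentaen-1-yn-1-yl]-4-(tert-butyldimethylsilyloxy)-2,6,6-trimethylcyclohex-1-ene
Product: 16 tributyl{(2E,4E,6E,8E,10E)-13-[(4R)-4-(tert-butyldimethylsilyloxy)-2,6,6-trimethylcyclohex-1-en-1-yl]-2,7,11-trimethyltrideca-2,4,6,8,10-pentaen-12-yn-1-yl}phosphonium bromide
Conditions: PBu3, CH2Cl2/EtOAc, −20 °C → rt
Reagents that add atoms: tributylphosphine CCCCP(CCCC)CCCC
Why: Rapid SN2 capture of the primary polyenyl bromide by tributylphosphine gives the stable conjugated phosphonium salt.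

Step 12
Reactants: 6 (4R)-4-(tert-butyldimethylsilyloxy)-2,6,6-trimethylcyclohex-1-en-1-yl trifluoromethanesulfonate
Product: 17 methyl (4R)-4-(tert-butyldimethylsilyloxy)-2,6,6-trimethylcyclohex-1-ene-1-carboxylate
Conditions: Pd(OAc)2 (5 mol %), PPh3 (10 mol %), CO (1 atm), MeOH, Et3N, DMF, 60 °C
Reagents that add atoms: carbon monoxide [C-]#[O+]; methanol CO
Why: Palladium-catalysed methoxycarbonylation of an enol triflate (oxidative addition to zerovalent palladium, CO insertion, methanolysis) installs C7 with the double bond fixed in place.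

Step 13
Reactants: 17 methyl (4R)-4-(tert-butyldimethylsilyloxy)-2,6,6-trimethylcyclohex-1-ene-1-carboxylate
Product: 18 [(4R)-4-(tert-butyldimethylsilyloxy)-2,6,6-trimethylcyclohex-1-en-1-yl]methanol
Conditions: iBu2AlH, CH2Cl2, −78 → 0 °C
Reagents that add atoms: none
Why: Aluminium hydride 1,2-reduction of the hindered enoate gives the primary allylic alcohol needed for directed epoxidation.

Step 14
Reactants: 18 [(4R)-4-(tert-butyldimethylsilyloxy)-2,6,6-trimethylcyclohex-1-en-1-yl]methanol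
Product: 19 [(1R,4S,6R)-4-(tert-butyldimethylsilyloxy)-2,2,6-trimethyl-7-oxabicyclo[4.1.0]heptan-1-yl]methanol
Conditions: Ti(OiPr)4 (0.3 equiv), D-(−)-diethyl tartrate (0.36 equiv), tBuOOH, 4 Å molecular sieves, CH2Cl2, −20 °C
Reagents that add atoms: tert-butyl hydroperoxide CC(C)(C)OO
Why: Sharpless asymmetric epoxidation, in which the tetravalent titanium/D-(−)-tartrate complex delivers oxygen to the alkene face anti to the silyloxy group (reagent control reinforced by the substrate's own anti preference), setting both oxirane stereocentres.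

Step 15
Reactants: 19 [(1R,4S,6R)-4-(tert-butyldimethylsilyloxy)-2,2,6-trimethyl-7-oxabicyclo[4.1.0]heptan-1-yl]methanol
Product: 20 (1S,4S,6R)-4-(tert-butyldimethylsilyloxy)-2,2,6-trimethyl-7-oxabicyclo[4.1.0]heptane-1-carbaldehyde
Conditions: Dess–Martin periodinane, pyridine, CH2Cl2, 0 °C → rt
Reagents that add atoms: none
Why: Buffered periodinane oxidation gives the epoxy aldehyde, which has no α-hydrogen and so cannot epimerise or eliminate.

Step 16
Reactants: 20 (1S,4S,6R)-4-(tert-butyldimethylsilyloxy)-2,2,6-trimethyl-7-oxabicyclo[4.1.0]heptane-1-carbaldehyde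
Product: 21 (1S,4S,6R)-4-(tert-butyldimethylsilyloxy)-1-ethenyl-2,2,6-trimethyl-7-oxabicyclo[4.1.0]heptane
Conditions: Ph3PCH3Br, KOtBu, THF, 0 °C → rt
Reagents that add atoms: methyltriphenylphosphonium bromide C[P+](c1ccccc1)(c1ccccc1)c1ccccc1.[Br-]
Why: Wittig methylenation with the small, reactive non-stabilised ylide works on hindered non-enolisable aldehydes and adds the C8 carbon; the tetrasubstituted oxirane is inert to the ylide.

Step 17
Reactants: 21 (1S,4S,6R)-4-(tert-butyldimethylsilyloxy)-1-ethenyl-2,2,6-trimethyl-7-oxabicyclo[4.1.0]heptane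
Product: 23 2-[(1S,4S,6R)-4-(tert-butyldimethylsilyloxy)-2,2,6-trimethyl-7-oxabicyclo[4.1.0]heptan-1-yl]ethan-1-ol, via B-alkyl-9-BBN 22 (not isolated)
Conditions: 9-BBN, THF, 0 °C → rt; then NaOH, H2O2, 0 °C
Reagents that add atoms: hydrogen peroxide OO
Why: Anti-Markovnikov hydroboration–oxidation, in which the bulky dialkylborane places boron only on the terminal carbon (γ to the oxirane oxygen, so no β-elimination) and alkaline peroxide leaves the tetrasubstituted epoxide intact.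

Step 18
Reactants: 23 2-[(1S,4S,6R)-4-(tert-butyldimethylsilyloxy)-2,2,6-trimethyl-7-oxabicyclo[4.1.0]heptan-1-yl]ethan-1-ol
Product: 24 2-[(1S,4S,6R)-4-(tert-butyldimethylsilyloxy)-2,2,6-trimethyl-7-oxabicyclo[4.1.0]heptan-1-yl]acetaldehyde
Conditions: Dess–Martin periodinane, pyridine, CH2Cl2, 0 °C; used at once
Reagents that add atoms: none
Why: Periodinane oxidation under buffered, essentially neutral conditions avoids the base-induced E1cB opening to which a β,γ-epoxy aldehyde is prone.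

Step 19
Reactants: 25 ethyl but-2-ynoate
Product: 27 ethyl (2E)-3-(tributylstannyl)but-2-enoate, via vinylcopper adduct 26 (not isolated)
Conditions: Bu3SnH, LiN(iPr)2, THF, −30 °C; CuBr·SMe2, −78 °C; then 25, MeOH, −78 °C
Reagents that add atoms: tributylstannane CCCC[SnH](CCCC)CCCC
Why: Stannylcupration of an ynoate, a syn addition of tin and copper with tin at the β-carbon, followed by immediate protonation of the vinylcopper by methanol at −78 °C, gives the kinetic (E)-β-stannyl enoate.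

Step 20
Reactants: 27 ethyl (2E)-3-(tributylstannyl)but-2-enoate
Product: 28 ethyl (2E)-3-iodobut-2-enoate
Conditions: I2, CH2Cl2, 0 °C
Reagents that add atoms: iodine II
Why: Iododestannylation occurs by ipso substitution with retention of alkene geometry.

Step 21
Reactants: 24 2-[(1S,4S,6R)-4-(tert-butyldimethylsilyloxy)-2,2,6-trimethyl-7-oxabicyclo[4.1.0]heptan-1-yl]acetaldehyde; 28 ethyl (2E)-3-iodobut-2-enoate
Product: 30 ethyl (2E,4RS)-5-[(1S,4S,6R)-4-(tert-butyldimethylsilyloxy)-2,2,6-trimethyl-7-oxabicyclo[4.1.0]heptan-1-yl]-4-hydroxy-3-methylpent-2-enoate (C8 epimers), via vinylchromium dichloride 29 (not isolated)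
Conditions: CrCl2 (4 equiv), NiCl2 (1 mol %), DMSO, rt
Reagents that add atoms: none
Why: Nozaki–Hiyama–Kishi coupling, in which a nickel-catalysed vinylchromium species (trivalent chromium) adds chemoselectively to the aldehyde under non-basic conditions with retention of the (E)-geometry, sparing the labile aldehyde, the ester and the silyl ether; the new C8 carbinol forms as both epimers, which is harmless because C8 ends as the ketone.

Step 22
Reactants: 30 ethyl (2E,4RS)-5-[(1S,4S,6R)-4-(tert-butyldimethylsilyloxy)-2,2,6-trimethyl-7-oxabicyclo[4.1.0]heptan-1-yl]-4-hydroxy-3-methylpent-2-enoate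
Product: 31 ethyl (2E,4RS)-4-(tert-butyldimethylsilyloxy)-5-[(1S,4S,6R)-4-(tert-butyldimethylsilyloxy)-2,2,6-trimethyl-7-oxabicyclo[4.1.0]heptan-1-yl]-3-methylpent-2-enoate
Conditions: TBSCl, imidazole, DMAP (cat.), DMF, rt → 40 °C
Reagents that add atoms: tert-butyldimethylsilyl chloride CC(C)(C)[Si](C)(C)Cl
Why: Base-mediated silylation (no Lewis acid that could open the oxirane) masks the C8 alcohol so that all three hydroxyls can be released together later.

Step 23
Reactants: 31 ethyl (2E,4RS)-4-(tert-butyldimethylsilyloxy)-5-[(1S,4S,6R)-4-(tert-butyldimethylsilyloxy)-2,2,6-trimethyl-7-oxabicyclo[4.1.0]heptan-1-yl]-3-methylpent-2-enoate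
Product: 32 (2E,4RS)-4-(tert-butyldimethylsilyloxy)-5-[(1S,4S,6R)-4-(tert-butyldimethylsilyloxy)-2,2,6-trimethyl-7-oxabicyclo[4.1.0]heptan-1-yl]-3-methylpent-2-en-1-ol
Conditions: iBu2AlH, CH2Cl2, −78 °C
Reagents that add atoms: none
Why: Aluminium hydride 1,2-reduction of the enoate at −78 °C gives the allylic alcohol, a temperature at which the tetrasubstituted epoxide and silyl ethers are inert.

Step 24
Reactants: 32 (2E,4RS)-4-(tert-butyldimethylsilyloxy)-5-[(1S,4S,6R)-4-(tert-butyldimethylsilyloxy)-2,2,6-trimethyl-7-oxabicyclo[4.1.0]heptan-1-yl]-3-methylpent-2-en-1-ol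
Product: 33 (2E,4RS)-4-(tert-butyldimethylsilyloxy)-5-[(1S,4S,6R)-4-(tert-butyldimethylsilyloxy)-2,2,6-trimethyl-7-oxabicyclo[4.1.0]heptan-1-yl]-3-methylpent-2-enal
Conditions: MnO2, CH2Cl2, rt
Reagents that add atoms: none
Why: Allylic oxidation with manganese dioxide gives the (E)-enal under neutral conditions without over-oxidation.

Step 25
Reactants: 16 tributyl{(2E,4E,6E,8E,10E)-13-[(4R)-4-(tert-butyldimethylsilyloxy)-2,6,6-trimethylcyclohex-1-en-1-yl]-2,7,11-trimethyltrideca-2,4,6,8,10-pentaen-12-yn-1-yl}phosphonium bromide; 33 (2E,4RS)-4-(tert-butyldimethylsilyloxy)-5-[(1S,4S,6R)-4-(tert-butyldimethylsilyloxy)-2,2,6-trimethyl-7-oxabicyclo[4.1.0]heptan-1-yl]-3-methylpent-2-enal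
Product: 35 (all-E,3S,5R,6S,8RS,3'R)-3,8,3'-tris(tert-butyldimethylsilyloxy)-5,6-epoxy-7',8'-didehydro-5,6,7,8-tetrahydro-β,β-carotene, via C25 ylide 34 (not isolated)
Conditions: NaOMe, MeOH/CH2Cl2, 0 °C → rt, argon, dark; chromatography on deactivated silica
Reagents that add atoms: none
Why: Wittig olefination forms C11=C12 with the (E)-preference of a tributylphosphonium polyenyl ylide, and because C8 is still a silyl ether there is no base-labile β,γ-epoxy ketone present.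

Step 26
Reactants: 35 (all-E,3S,5R,6S,8RS,3'R)-3,8,3'-tris(tert-butyldimethylsilyloxy)-5,6-epoxy-7',8'-didehydro-5,6,7,8-tetrahydro-β,β-carotene
Product: 36 (all-E,3S,5R,6S,8RS,3'R)-5,6-epoxy-7',8'-didehydro-5,6,7,8-tetrahydro-β,β-carotene-3,8,3'-triol
Conditions: Bu4NF, THF, 0 °C → rt, dark
Reagents that add atoms: none
Why: Fluoride-mediated global desilylation, done while C8 is still an alcohol so that the basic fluoride meets no enolisable epoxy ketone.

Step 27
Reactants: 36 (all-E,3S,5R,6S,8RS,3'R)-5,6-epoxy-7',8'-didehydro-5,6,7,8-tetrahydro-β,β-carotene-3,8,3'-triol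
Product: 37 halocynthiaxanthin, (3S,5R,6S,3'R)-5,6-epoxy-3,3'-dihydroxy-7',8'-didehydro-5,6,7,8-tetrahydro-β,β-caroten-8-one
Conditions: MnO2, CH2Cl2, rt, dark
Reagents that add atoms: none
Why: Manganese dioxide oxidises only the allylic (polyene-conjugated) C8 carbinol and leaves the saturated C3 and C3' alcohols alone, both C8 epimers converge on the ketone, and the neutral medium spares the β,γ-epoxy ketone.

## Compound list

1 | 2,6,6-trimethylcyclohex-2-ene-1,4-dione (ketoisophorone) | CC1=CC(=O)CC(C)(C)C1=O | starting material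
2 | (6R)-2,2,6-trimethylcyclohexane-1,4-dione | C[C@@H]1CC(=O)CC(C)(C)C1=O | intermediate
3 | (4R,6R)-4-hydroxy-2,2,6-trimethylcyclohexan-1-one | C[C@@H]1C[C@@H](O)CC(C)(C)C1=O | intermediate
4 | (4R,6R)-4-(tert-butyldimethylsilyloxy)-2,2,6-trimethylcyclohexan-1-one | C[C@@H]1C[C@@H](O[Si](C)(C)C(C)(C)C)CC(C)(C)C1=O | intermediate
5 | lithium (4R)-4-(tert-butyldimethylsilyloxy)-2,6,6-trimethylcyclohex-1-en-1-olate | CC1=C(O[Li])C(C)(C)C[C@H](O[Si](C)(C)C(C)(C)C)C1 | intermediate (not isolated)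
6 | (4R)-4-(tert-butyldimethylsilyloxy)-2,6,6-trimethylcyclohex-1-en-1-yl trifluoromethanesulfonate | CC1=C(OS(=O)(=O)C(F)(F)F)C(C)(C)C[C@H](O[Si](C)(C)C(C)(C)C)C1 | intermediate
7 | (E)-3-methylpent-2-en-4-yn-1-ol | C#C/C(C)=C/CO | starting material
8 | (2E)-5-[(4R)-4-(tert-butyldimethylsilyloxy)-2,6,6-trimethylcyclohex-1-en-1-yl]-3-methylpent-2-en-4-yn-1-ol | CC1=C(C#C/C(C)=C/CO)C(C)(C)C[C@H](O[Si](C)(C)C(C)(C)C)C1 | intermediate
9 | (4R)-1-[(3E)-5-bromo-3-methylpent-3-en-1-yn-1-yl]-4-(tert-butyldimethylsilyloxy)-2,6,6-trimethylcyclohex-1-ene | CC1=C(C#C/C(C)=C/CBr)C(C)(C)C[C@H](O[Si](C)(C)C(C)(C)C)C1 | intermediate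
10 | tributyl{(2E)-5-[(4R)-4-(tert-butyldimethylsilyloxy)-2,6,6-trimethylcyclohex-1-en-1-yl]-3-methylpent-2-en-4-yn-1-yl}phosphonium bromide | CC1=C(C#C/C(C)=C/C[P+](CCCC)(CCCC)CCCC)C(C)(C)C[C@H](O[Si](C)(C)C(C)(C)C)C1.[Br-] | intermediate
11 | (2E,4E,6E)-2,7-dimethylocta-2,4,6-trienedial | O=C/C(C)=C/C=C/C=C(C)/C=O | starting material
12 | tributyl{(2E)-5-[(4R)-4-(tert-butyldimethylsilyloxy)-2,6,6-trimethylcyclohex-1-en-1-yl]-3-methylpent-2-en-4-yn-1-ylidene}phosphorane | CC1=C(C#C/C(C)=C/C=P(CCCC)(CCCC)CCCC)C(C)(C)C[C@H](O[Si](C)(C)C(C)(C)C)C1 | intermediate (not isolated)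
13 | (2E,4E,6E,8E,10E)-13-[(4R)-4-(tert-butyldimethylsilyloxy)-2,6,6-trimethylcyclohex-1-en-1-yl]-2,7,11-trimethyltrideca-2,4,6,8,10-pentaen-12-ynal | CC1=C(C#C/C(C)=C/C=C/C(C)=C/C=C/C=C(C)/C=O)C(C)(C)C[C@H](O[Si](C)(C)C(C)(C)C)C1 | intermediate
14 | (2E,4E,6E,8E,10E)-13-[(4R)-4-(tert-butyldimethylsilyloxy)-2,6,6-trimethylcyclohex-1-en-1-yl]-2,7,11-trimethyltrideca-2,4,6,8,10-pentaen-12-yn-1-ol | CC1=C(C#C/C(C)=C/C=C/C(C)=C/C=C/C=C(C)/CO)C(C)(C)C[C@H](O[Si](C)(C)C(C)(C)C)C1 | intermediate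
15 | (4R)-1-[(3E,5E,7E,9E,11E)-13-bromo-3,7,12-trimethyltrideca-3,5,7,9,11-pentaen-1-yn-1-yl]-4-(tert-butyldimethylsilyloxy)-2,6,6-trimethylcyclohex-1-ene | CC1=C(C#C/C(C)=C/C=C/C(C)=C/C=C/C=C(C)/CBr)C(C)(C)C[C@H](O[Si](C)(C)C(C)(C)C)C1 | intermediate
16 | tributyl{(2E,4E,6E,8E,10E)-13-[(4R)-4-(tert-butyldimethylsilyloxy)-2,6,6-trimethylcyclohex-1-en-1-yl]-2,7,11-trimethyltrideca-2,4,6,8,10-pentaen-12-yn-1-yl}phosphonium bromide | CC1=C(C#C/C(C)=C/C=C/C(C)=C/C=C/C=C(C)/C[P+](CCCC)(CCCC)CCCC)C(C)(C)C[C@H](O[Si](C)(C)C(C)(C)C)C1.[Br-] | intermediate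
17 | methyl (4R)-4-(tert-butyldimethylsilyloxy)-2,6,6-trimethylcyclohex-1-ene-1-carboxylate | CC1=C(C(=O)OC)C(C)(C)C[C@H](O[Si](C)(C)C(C)(C)C)C1 | intermediate
18 | [(4R)-4-(tert-butyldimethylsilyloxy)-2,6,6-trimethylcyclohex-1-en-1-yl]methanol | CC1=C(CO)C(C)(C)C[C@H](O[Si](C)(C)C(C)(C)C)C1 | intermediate
19 | [(1R,4S,6R)-4-(tert-butyldimethylsilyloxy)-2,2,6-trimethyl-7-oxabicyclo[4.1.0]heptan-1-yl]methanol (oxirane trans to the silyloxy group) | OC[C@@]12O[C@]1(C)C[C@@H](O[Si](C)(C)C(C)(C)C)CC2(C)C | intermediate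
20 | (1S,4S,6R)-4-(tert-butyldimethylsilyloxy)-2,2,6-trimethyl-7-oxabicyclo[4.1.0]heptane-1-carbaldehyde | O=C[C@@]12O[C@]1(C)C[C@@H](O[Si](C)(C)C(C)(C)C)CC2(C)C | intermediate
21 | (1S,4S,6R)-4-(tert-butyldimethylsilyloxy)-1-ethenyl-2,2,6-trimethyl-7-oxabicyclo[4.1.0]heptane | C=C[C@@]12O[C@]1(C)C[C@@H](O[Si](C)(C)C(C)(C)C)CC2(C)C | intermediate
22 | 9-{2-[(1S,4S,6R)-4-(tert-butyldimethylsilyloxy)-2,2,6-trimethyl-7-oxabicyclo[4.1.0]heptan-1-yl]ethyl}-9-borabicyclo[3.3.1]nonane | B1(CC[C@@]23O[C@]2(C)C[C@@H](O[Si](C)(C)C(C)(C)C)CC3(C)C)C2CCCC1CCC2 | intermediate (not isolated)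
23 | 2-[(1S,4S,6R)-4-(tert-butyldimethylsilyloxy)-2,2,6-trimethyl-7-oxabicyclo[4.1.0]heptan-1-yl]ethan-1-ol | OCC[C@@]12O[C@]1(C)C[C@@H](O[Si](C)(C)C(C)(C)C)CC2(C)C | intermediate
24 | 2-[(1S,4S,6R)-4-(tert-butyldimethylsilyloxy)-2,2,6-trimethyl-7-oxabicyclo[4.1.0]heptan-1-yl]acetaldehyde | O=CC[C@@]12O[C@]1(C)C[C@@H](O[Si](C)(C)C(C)(C)C)CC2(C)C | intermediate
25 | ethyl but-2-ynoate | CC#CC(=O)OCC | starting material
26 | ethyl (2Z)-2-cuprio-3-(tributylstannyl)but-2-enoate | CCOC(=O)/C([Cu])=C(\C)[Sn](CCCC)(CCCC)CCCC | intermediate (not isolated)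
27 | ethyl (2E)-3-(tributylstannyl)but-2-enoate | CCOC(=O)/C=C(\C)[Sn](CCCC)(CCCC)CCCC | intermediate
28 | ethyl (2E)-3-iodobut-2-enoate | CCOC(=O)/C=C(\C)I | intermediate
29 | ethyl (2E)-3-(dichlorochromio)but-2-enoate | CCOC(=O)/C=C(\C)[Cr](Cl)Cl | intermediate (not isolated)
30 | ethyl (2E,4RS)-5-[(1S,4S,6R)-4-(tert-butyldimethylsilyloxy)-2,2,6-trimethyl-7-oxabicyclo[4.1.0]heptan-1-yl]-4-hydroxy-3-methylpent-2-enoate | CCOC(=O)/C=C(\C)C(O)C[C@@]12O[C@]1(C)C[C@@H](O[Si](C)(C)C(C)(C)C)CC2(C)C | intermediate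
31 | ethyl (2E,4RS)-4-(tert-butyldimethylsilyloxy)-5-[(1S,4S,6R)-4-(tert-butyldimethylsilyloxy)-2,2,6-trimethyl-7-oxabicyclo[4.1.0]heptan-1-yl]-3-methylpent-2-enoate | CCOC(=O)/C=C(\C)C(O[Si](C)(C)C(C)(C)C)C[C@@]12O[C@]1(C)C[C@@H](O[Si](C)(C)C(C)(C)C)CC2(C)C | intermediate
32 | (2E,4RS)-4-(tert-butyldimethylsilyloxy)-5-[(1S,4S,6R)-4-(tert-butyldimethylsilyloxy)-2,2,6-trimethyl-7-oxabicyclo[4.1.0]heptan-1-yl]-3-methylpent-2-en-1-ol | OC/C=C(\C)C(O[Si](C)(C)C(C)(C)C)C[C@@]12O[C@]1(C)C[C@@H](O[Si](C)(C)C(C)(C)C)CC2(C)C | intermediate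
33 | (2E,4RS)-4-(tert-butyldimethylsilyloxy)-5-[(1S,4S,6R)-4-(tert-butyldimethylsilyloxy)-2,2,6-trimethyl-7-oxabicyclo[4.1.0]heptan-1-yl]-3-methylpent-2-enal | O=C/C=C(\C)C(O[Si](C)(C)C(C)(C)C)C[C@@]12O[C@]1(C)C[C@@H](O[Si](C)(C)C(C)(C)C)CC2(C)C | intermediate
34 | tributyl{(2E,4E,6E,8E,10E)-13-[(4R)-4-(tert-butyldimethylsilyloxy)-2,6,6-trimethylcyclohex-1-en-1-yl]-2,7,11-trimethyltrideca-2,4,6,8,10-pentaen-12-yn-1-ylidene}phosphorane | CC1=C(C#C/C(C)=C/C=C/C(C)=C/C=C/C=C(C)/C=P(CCCC)(CCCC)CCCC)C(C)(C)C[C@H](O[Si](C)(C)C(C)(C)C)C1 | intermediate (not isolated)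
35 | (all-E,3S,5R,6S,8RS,3'R)-3,8,3'-tris(tert-butyldimethylsilyloxy)-5,6-epoxy-7',8'-didehydro-5,6,7,8-tetrahydro-β,β-carotene | CC1=C(C#C/C(C)=C/C=C/C(C)=C/C=C/C=C(C)/C=C/C=C(\C)C(O[Si](C)(C)C(C)(C)C)C[C@@]23O[C@]2(C)C[C@@H](O[Si](C)(C)C(C)(C)C)CC3(C)C)C(C)(C)C[C@H](O[Si](C)(C)C(C)(C)C)C1 | intermediate
36 | (all-E,3S,5R,6S,8RS,3'R)-5,6-epoxy-7',8'-didehydro-5,6,7,8-tetrahydro-β,β-carotene-3,8,3'-triol | CC1=C(C#C/C(C)=C/C=C/C(C)=C/C=C/C=C(C)/C=C/C=C(\C)C(O)C[C@@]23O[C@]2(C)C[C@@H](O)CC3(C)C)C(C)(C)C[C@H](O)C1 | intermediate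
37 | halocynthiaxanthin, (3S,5R,6S,3'R)-5,6-epoxy-3,3'-dihydroxy-7',8'-didehydro-5,6,7,8-tetrahydro-β,β-caroten-8-one | CC1=C(C#C/C(C)=C/C=C/C(C)=C/C=C/C=C(C)/C=C/C=C(\C)C(=O)C[C@@]23O[C@]2(C)C[C@@H](O)CC3(C)C)C(C)(C)C[C@H](O)C1 | target

## Step count and risks

Total step count: 27.
Longest linear sequence: 18 steps (1 → 2 → 3 → 4 → 6 → 17 → 18 → 19 → 20 → 21 → 23 → 24 → 30 → 31 → 32 → 33 → 35 → 36 → 37).

Steps most likely to fail:

Step 17 (hydroboration of the vinyl epoxide). The borane may open the allylic oxirane reductively or react sluggishly at the neopentyl-type vinyl group. Fallback: leave the route at epoxy aldehyde 20 and homologate by an enol ether instead of by methylenation/hydroboration/oxidation. A Wittig reaction with methoxymethylenetriphenylphosphorane (from Ph3PCH2OMe chloride and KN(SiMe3)2, THF, −78 → 0 °C) gives the enol ether (1S,4S,6R)-4-(tert-butyldimethylsilyloxy)-1-(2-methoxyethenyl)-2,2,6-trimethyl-7-oxabicyclo[4.1.0]heptane F1 as an E/Z mixture. Near-neutral hydrolysis (Hg(OAc)2, THF/H2O, 0 °C, then aqueous KI) brings the material back to the route at aldehyde 24, so 21, 22 and 23 are bypassed.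

Step 21 (chromium/nickel coupling with the labile β,γ-epoxy aldehyde from step 18). Trivalent chromium may act as a Lewis acid on the oxirane or on the product alkoxide, or the aldehyde may eliminate before it couples. Fallback: set out from 24 and 28 and use a preformed organolithium at low temperature with a different end of the sequence. Reduce 28 with iBu2AlH (CH2Cl2, −78 °C) to (E)-3-iodobut-2-en-1-ol F2. Treat it with n-BuLi and then t-BuLi (2 equiv, Et2O, −78 °C) to give lithium (Z)-3-lithiobut-2-en-1-olate F3. Add 24 at −78 °C and quench cold to obtain (2E,4RS)-5-[(1S,4S,6R)-4-(tert-butyldimethylsilyloxy)-2,2,6-trimethyl-7-oxabicyclo[4.1.0]heptan-1-yl]-3-methylpent-2-ene-1,4-diol F4. Oxidise only the primary allylic alcohol with TEMPO/PhI(OAc)2 to (2E,4RS)-5-[(1S,4S,6R)-4-(tert-butyldimethylsilyloxy)-2,2,6-trimethyl-7-oxabicyclo[4.1.0]heptan-1-yl]-4-hydroxy-3-methylpent-2-enal F5. Silylation (TBSCl, imidazole, DMF) returns to the route at enal 33, bypassing 30, 31 and 32.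

Step 25 (last Wittig union). The C25 ylide delocalises its charge through the whole enyne chain, which can scramble double-bond geometry (notably at C9'), and the C25 bromide and salt behind it (steps 10 and 11) are fragile. Fallback: reverse the polarity, setting out from 32 and 13. An Appel reaction on 32 (CBr4, PPh3, CH2Cl2, −20 °C) gives (1S,4S,6R)-1-[(2RS,3E)-5-bromo-2-(tert-butyldimethylsilyloxy)-3-methylpent-3-en-1-yl]-4-(tert-butyldimethylsilyloxy)-2,2,6-trimethyl-7-oxabicyclo[4.1.0]heptane F6. PBu3 then gives tributyl{(2E,4RS)-4-(tert-butyldimethylsilyloxy)-5-[(1S,4S,6R)-4-(tert-butyldimethylsilyloxy)-2,2,6-trimethyl-7-oxabicyclo[4.1.0]heptan-1-yl]-3-methylpent-2-en-1-yl}phosphonium bromide F7. Its ylide (NaOMe, CH2Cl2/MeOH, −20 °C, kept cold to suppress loss of the C8 silyloxy group) is condensed with C25 aldehyde 13, which carries no carbanion and so keeps its geometry. This comes back to the route at 35 and bypasses 14, 15, 16 and 33.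

## Further compounds

F1 | step 17 | (1S,4S,6R)-4-(tert-butyldimethylsilyloxy)-1-(2-methoxyethenyl)-2,2,6-trimethyl-7-oxabicyclo[4.1.0]heptane (E/Z mixture) | COC=C[C@@]12O[C@]1(C)C[C@@H](O[Si](C)(C)C(C)(C)C)CC2(C)C
F2 | step 21 | (E)-3-iodobut-2-en-1-ol | OC/C=C(\C)I
F3 | step 21 | lithium (Z)-3-lithiobut-2-en-1-olate | [Li]OC/C=C(\C)[Li]
F4 | step 21 | (2E,4RS)-5-[(1S,4S,6R)-4-(tert-butyldimethylsilyloxy)-2,2,6-trimethyl-7-oxabicyclo[4.1.0]heptan-1-yl]-3-methylpent-2-ene-1,4-diol | OC/C=C(\C)C(O)C[C@@]12O[C@]1(C)C[C@@H](O[Si](C)(C)C(C)(C)C)CC2(C)C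
F5 | step 21 | (2E,4RS)-5-[(1S,4S,6R)-4-(tert-butyldimethylsilyloxy)-2,2,6-trimethyl-7-oxabicyclo[4.1.0]heptan-1-yl]-4-hydroxy-3-methylpent-2-enal | O=C/C=C(\C)C(O)C[C@@]12O[C@]1(C)C[C@@H](O[Si](C)(C)C(C)(C)C)CC2(C)C
F6 | step 25 | (1S,4S,6R)-1-[(2RS,3E)-5-bromo-2-(tert-butyldimethylsilyloxy)-3-methylpent-3-en-1-yl]-4-(tert-butyldimethylsilyloxy)-2,2,6-trimethyl-7-oxabicyclo[4.1.0]heptane | BrC/C=C(\C)C(O[Si](C)(C)C(C)(C)C)C[C@@]12O[C@]1(C)C[C@@H](O[Si](C)(C)C(C)(C)C)CC2(C)C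
F7 | step 25 | tributyl{(2E,4RS)-4-(tert-butyldimethylsilyloxy)-5-[(1S,4S,6R)-4-(tert-butyldimethylsilyloxy)-2,2,6-trimethyl-7-oxabicyclo[4.1.0]heptan-1-yl]-3-methylpent-2-en-1-yl}phosphonium bromide | CCCC[P+](CCCC)(CCCC)C/C=C(\C)C(O[Si](C)(C)C(C)(C)C)C[C@@]12O[C@]1(C)C[C@@H](O[Si](C)(C)C(C)(C)C)CC2(C)C.[Br-]
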